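**Assumption:** the sense of induction of lithium bis(1-phenylethyl)amide on cis-2,6-dimethylcyclohexanone is taken from the 4-substituted cyclohexanone series, which points to the (S,S)-amide; if chiral GC of 4 shows the opposite sense, the (R,R)-amide is used.

## Retrosynthetic overview

1. Right-hand ring: the carbocycle of 2,6-dimethylphenol 1 is dearomatised to meso ketone 2 and desymmetrised (enolate 3) to (S)-2,2,6-trimethylcyclohexanone 4. This is the key step; it sets C-5' and the gem-dimethyl carbon together.
2. Left-hand ring and chain: bought intact as β-apo-8'-carotenal 5 (C30) and homologated to the C31 alkyne 6.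
3. Disconnection C-6'/C-7': lithium acetylide 7 plus ketone 4 give the C40 alkynyl carbinol 8.
4. Disconnection "retro shift": 8 → E-allylic carbinol 9 → target 10 by loss of 6'-OH and H-4, which moves all ten chain C=C bonds by one position.
5. Ring order: no ring is built. The right ring is finished first (steps 1–2); the left ring is turned into its 4-ene/6-ylidene form in the last step.

## Route

Step 1
Reactants: 1 2,6-dimethylphenol
Product: 2 cis-2,6-dimethylcyclohexanone (meso; 2R,6S)
Conditions: H2 (10 bar), 5% Pd/C, cyclohexane, 140 °C; NaOMe (cat.), MeOH, 25 °C; fractional distillation (cis ≥ 97%)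
Reagents that add atoms: none
Why: Heterogeneous Pd-catalysed arene hydrogenation of a phenol stops at the ketone because the enol tautomerises and the hindered C=O is reduced only slowly over Pd, and methoxide equilibration then fixes the two methyl groups cis (diequatorial), which is the meso isomer.

Step 2
Reactants: 2 cis-2,6-dimethylcyclohexanone
Product: 4 (S)-2,2,6-trimethylcyclohexanone, via lithium (6S)-2,6-dimethylcyclohexenolate 3 (not isolated)
Conditions: (S,S)-bis(1-phenylethyl)amine (1.2 equiv), n-BuLi (1.15 equiv), LiCl (0.6 equiv), THF, −78 °C; 2 added over 1 h at −95 °C; MeI (3 equiv), −95 → −40 °C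
Reagents that add atoms: iodomethane, CI
Why: Enantioselective deprotonation of a meso ketone by a C2-symmetric chiral lithium amide (Simpkins–Koga desymmetrisation) removes the α-H at the (2R)-carbon so that the untouched C-6 stays S, and the non-equilibrating enolate 3 is C-methylated at the deprotonated carbon without a silyl enol ether detour (75–90% ee expected for this substrate class).

Step 3
Reactants: 5 all-E-8'-apo-β-caroten-8'-al (β-apo-8'-carotenal)
Product: 6 all-E C31 polyenyne (7',8'-didehydro-7'-apo-β-carotene; 5 with CH=O replaced by C≡CH)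
Conditions: TMSCHN2 (1.2 equiv), n-BuLi (1.15 equiv), THF, −78 °C; 5, −78 → 25 °C, dark, Ar
Reagents that add atoms: trimethylsilyldiazomethane, C[Si](C)(C)C=[N+]=[N-]
Why: Colvin alkyne homologation (1,2-addition of lithiated TMS-diazomethane, Peterson-type loss of Me3SiOLi, loss of N2 and 1,2-H shift of the alkylidene carbene) converts CH=O into C≡CH under non-acidic, low-temperature conditions that leave the all-E polyene untouched.

Step 4
Reactants: 6 all-E C31 polyenyne; 4 (S)-2,2,6-trimethylcyclohexanone
Product: 8 (5'S,6'R)-7',8'-didehydro-5',6'-dihydro-β,β-caroten-6'-ol, via lithium acetylide 7 (not isolated)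
Conditions: 6, n-BuLi (1.0 equiv), THF, −78 °C; 4 (1.5 equiv), −78 → 0 °C; H2O
Reagents that add atoms: none
Why: 1,2-Addition of a lithium acetylide to the hindered ketone (the union used for 2,2,6-trimethylcyclohexanones in carotenoid and abscisic acid syntheses) proceeds by axial attack without enolisation because the acetylide is weakly basic, so C-5' stays S while the new carbinol centre (mainly OH trans to the 5'-methyl) is destined to become sp2.

Step 5
Reactants: 8 (5'S,6'R)-7',8'-didehydro-5',6'-dihydro-β,β-caroten-6'-ol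
Product: 10 (5'S,6E,6'E)-4,5'-retro-β,β-carotene (CNP0257724.1), via allylic carbinol 9 (not isolated)
Conditions: Red-Al (3 equiv), THF, 0 → 25 °C; Rochelle-salt quench, extract, swap to CH2Cl2 (crude 9); p-TsOH·H2O (3 mol%), −30 → 0 °C, 15 min; Et3N; heptane, 80 °C, 1 h, dark; crystallise (CH2Cl2/MeOH)
Reagents that add atoms: none
Why: Alkoxide-directed trans-hydroalumination (Red-Al reduction of a propargylic alcohol) gives the E-allylic carbinol 9, whose ionisation yields a cation delocalised from C-6' to C-5 that loses H-4 as in the retinol → anhydroretinol retro-dehydration (E1, vinylogous), so every s-trans single bond becomes an E double bond, both exocyclic geometries settle in their thermodynamic A(1,3)-controlled forms, and C-5' is expected to survive because A(1,3) strain holds its H near the nodal plane of the cation.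

## Compound list

1 | 2,6-dimethylphenol | Cc1cccc(C)c1O | starting material
2 | cis-2,6-dimethylcyclohexanone (meso; 2R,6S) | O=C1[C@H](C)CCC[C@@H]1C | intermediate
3 | lithium (6S)-2,6-dimethylcyclohex-1-en-1-olate | [Li+].[O-]C1=C(C)CCC[C@@H]1C | intermediate (not isolated)
4 | (S)-2,2,6-trimethylcyclohexanone | O=C1[C@@H](C)CCCC1(C)C | intermediate
5 | all-E-8'-apo-β-caroten-8'-al (β-apo-8'-carotenal) | O=C/C(C)=C/C=C/C(C)=C/C=C/C=C(C)/C=C/C=C(C)/C=C/C1=C(C)CCCC1(C)C | starting material
6 | all-E C31 polyenyne (7',8'-didehydro-7'-apo-β-carotene) | C#C/C(C)=C/C=C/C(C)=C/C=C/C=C(C)/C=C/C=C(C)/C=C/C1=C(C)CCCC1(C)C | intermediate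
7 | lithium acetylide of 6 | [Li+].[C-]#C/C(C)=C/C=C/C(C)=C/C=C/C=C(C)/C=C/C=C(C)/C=C/C1=C(C)CCCC1(C)C | intermediate (not isolated)
8 | (5'S,6'R)-7',8'-didehydro-5',6'-dihydro-β,β-caroten-6'-ol (major carbinol epimer; both converge) | O[C@]1(C#C/C(C)=C/C=C/C(C)=C/C=C/C=C(C)/C=C/C=C(C)/C=C/C2=C(C)CCCC2(C)C)[C@@H](C)CCCC1(C)C | intermediate
9 | (5'S,6'S)-5',6'-dihydro-β,β-caroten-6'-ol (all-E) | O[C@]1(/C=C/C(C)=C/C=C/C(C)=C/C=C/C=C(C)/C=C/C=C(C)/C=C/C2=C(C)CCCC2(C)C)[C@@H](C)CCCC1(C)C | intermediate (not isolated)
10 | (5'S,6E,6'E)-4,5'-retro-β,β-carotene | CC1=CCCC(C)(C)\C1=C/C=C(C)/C=C/C=C(C)/C=C/C=C/C(C)=C/C=C/C(C)=C/C=C1\[C@@H](C)CCCC1(C)C | target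

## Step count and risks

Total: 5 steps. Longest linear sequence: 4 steps (1 → 2 → 4 → 8 → 10); the second branch is one step (5 → 6).

Steps most likely to fail:

1. **Step 5 (site of proton loss).** The delocalised cation can also lose H-5', giving achiral β,β-carotene (removed by chromatography), or a methyl proton, and E/Z mixtures at C-6/C-6' may need the thermal equilibration. The fallback never places a cation next to C-5'; it sets out from 5 and 4 and returns at 10. NaBH4 reduces 5 to all-E-8'-apo-β-caroten-8'-ol F1. Acid-catalysed dehydration of F1, the exact analogue of retinol → anhydroretinol, gives the retro C30 hydrocarbon F2 with a terminal C-8' methylene; here no tertiary ring hydrogen competes with H-4. Separately, 4 is converted by dimethylsulfonium methylide into the spiro-epoxide (4S)-4,8,8-trimethyl-1-oxaspiro[2.5]octane F3. Lewis-acid Meinwald rearrangement (MgBr2 or MABR) gives (6S)-2,2,6-trimethylcyclohexanecarbaldehyde F4. Tf2O with 2,6-di-tert-butyl-4-methylpyridine gives the enol triflate (E)-[(6S)-2,2,6-trimethylcyclohexylidene]methyl triflate F5. Heck coupling of F5 with the terminal methylene of F2 (Pd(OAc)2, PPh3, Et3N, DMF, 40 °C) forms the C-7'–C-8' bond and gives 10.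

2. **Step 2 (ee, sense of induction, over-methylation, residual trans-2).** The fallback uses enantioselective protonation instead of enantioselective deprotonation; it sets out from 2 and returns at 4. LDA/MeI gives racemic 2,2,6-trimethylcyclohexanone F6. LDA/TMSCl gives its only possible silyl enol ether, 2,6,6-trimethylcyclohex-1-en-1-yl trimethylsilyl ether F7. Protonation with a BINOL·SnCl4 Lewis-acid-assisted Brønsted acid (enantiomer chosen on small scale to give S) at −78 °C returns 4. In either case, if 4 is below 98% ee, the final 10 is polished by preparative chiral-phase HPLC.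

3. **Step 3 (lithiated diazo reagent on a C30 polyenal; sensitive polyenyne).** The fallback is a Corey–Fuchs sequence; it sets out from 5 and returns at 7. CBr4/PPh3/Zn gives the all-E 1,1-dibromo-olefin F8. Two equivalents of n-BuLi (Br/Li exchange, Fritsch–Buttenberg–Wiechell shift, deprotonation) give lithium acetylide 7 directly, which is quenched with 4 as in step 4 without isolating 6.

## Further compounds

F1 | step 5 | all-E-8'-apo-β-caroten-8'-ol | OC/C(C)=C/C=C/C(C)=C/C=C/C=C(C)/C=C/C=C(C)/C=C/C1=C(C)CCCC1(C)C
F2 | step 5 | retro C30 hydrocarbon (anhydro-8'-apo-β-carotenol; ring 4-ene, 6-ylidene, terminal C-8' methylene) | CC1=CCCC(C)(C)\C1=C/C=C(C)/C=C/C=C(C)/C=C/C=C/C(C)=C/C=C/C(C)=C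
F3 | step 5 | (4S)-4,8,8-trimethyl-1-oxaspiro[2.5]octane (spiro epimers) | C1OC12[C@@H](C)CCCC2(C)C
F4 | step 5 | (6S)-2,2,6-trimethylcyclohexane-1-carbaldehyde (C-1 epimers) | O=CC1[C@@H](C)CCCC1(C)C
F5 | step 5 | (E)-[(6S)-2,2,6-trimethylcyclohexylidene]methyl trifluoromethanesulfonate | FC(F)(F)S(=O)(=O)O/C=C1\[C@@H](C)CCCC1(C)C
F6 | step 2 | rac-2,2,6-trimethylcyclohexanone | CC1CCCC(C)(C)C1=O
F7 | step 2 | 2,6,6-trimethylcyclohex-1-en-1-yl trimethylsilyl ether | CC1=C(O[Si](C)(C)C)C(C)(C)CCC1
F8 | step 3 | all-E 1,1-dibromo-olefin of 5 (CH=O replaced by CH=CBr2) | BrC(Br)=C/C(C)=C/C=C/C(C)=C/C=C/C=C(C)/C=C/C=C(C)/C=C/C1=C(C)CCCC1(C)C
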